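**Plan**
1. Eudesmane numbering is used, and β is the face of the C10 methyl group (C14). Enabling feature: in ring A the C3 oxygen lies 1,4 across the ring from the quaternary C10, and the C3 and C6 oxygens are 1,4-related through C4–C5. Ring A can therefore be a 4,4-disubstituted cyclohexa-2,5-dienone (C3 carbonyl, prochiral C10), and C6 an acyl anion that attacks C5.
2. Retrosynthetic cuts, in order: C4–OH and the C3–O/C4–O epoxide of a C3=C4 olefin, O6–benzoyl, C4–C15, C5–C6 (opens ring B), the two annulation bonds of ring A, C9=C10 (metathesis), C7–C8 (allylation).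
3. Forward: the C6–C9 chain is made first and C10/C14 are added by cross metathesis. Ring A is annulated with methyl vinyl ketone and dehydrogenated, ring B closes in the carbene-catalysed step, and ring A is decorated last.
4. C7 is set as R by an oxazolidinone auxiliary. This centre and the chiral carbene together pick one dienone arm and so fix C10. The tether forces a cis closure, so C5 and C7 are afterwards inverted together by equilibrating the C6 ketone to the trans-decalone with equatorial isopropyl.
5. C6 comes from α-face hydride attack, because C14 blocks the β face. The C3 carbonyl is traded for the C3=C4 olefin, and α-face epoxidation followed by trans-diaxial opening with water sets C3 and C4.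

Key step: step 11

Assumption: the triazolium salt is taken as whichever enantiomer favours the same dienone arm as the R-configured C7 centre (matched pair). Both enantiomers are equally available.

Step 1
Reactants: 1 (R)-4-benzyl-1,3-oxazolidin-2-one; 2 3-methylbutanoyl chloride
Product: 3 (R)-4-benzyl-3-(3-methylbutanoyl)-1,3-oxazolidin-2-one
Conditions: Et3N, 4-(dimethylamino)pyridine (cat.), CH2Cl2, 0 °C to rt
Reagents that add atoms: none
Why: N-acylation of an oxazolidinone by an acid chloride under nucleophilic catalysis is routine and touches no stereocentre.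

Step 2
Reactants: 3 (R)-4-benzyl-3-(3-methylbutanoyl)-1,3-oxazolidin-2-one; 4 allyl bromide
Product: 6 (R)-4-benzyl-3-[(2R)-2-isopropylpent-4-enoyl]-1,3-oxazolidin-2-one, via sodium Z-enolate 5 (not isolated)
Conditions: NaN(SiMe3)2, THF, −78 °C; then 4, −78 to −30 °C
Reagents that add atoms: none
Why: Evans asymmetric alkylation, in which the benzyl group shields one face of the chelated Z-enolate so that the reactive allylic halide enters from the other face and sets C7 as R.

Step 3
Reactants: 6 (R)-4-benzyl-3-[(2R)-2-isopropylpent-4-enoyl]-1,3-oxazolidin-2-one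
Product: 7 (2R)-2-isopropylpent-4-en-1-ol
Conditions: LiBH4, MeOH (1 equiv), Et2O, 0 °C
Reagents that add atoms: none
Why: reductive cleavage of the imide with methanol-activated LiBH4 gives the primary alcohol without enolisation, so C7 is retained and auxiliary 1 is recovered.

Step 4
Reactants: 7 (2R)-2-isopropylpent-4-en-1-ol
Product: 8 tert-butyl{[(2R)-2-isopropylpent-4-en-1-yl]oxy}diphenylsilane
Conditions: tert-butyl(chloro)diphenylsilane, imidazole, CH2Cl2, rt
Reagents that add atoms: tert-butyl(chloro)diphenylsilane, CC(C)(C)[Si](Cl)(c1ccccc1)c1ccccc1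
Why: silyl ether protection, with this group chosen because it prevents oxa-Michael addition of the hydroxyl to the enal of step 5 and survives the hot acetate buffer of step 7 and the quinone of step 8.

Step 5
Reactants: 8 tert-butyl{[(2R)-2-isopropylpent-4-en-1-yl]oxy}diphenylsilane; 9 methacrolein
Product: 10 (2E,5R)-5-{[(tert-butyldiphenylsilyl)oxy]methyl}-2,6-dimethylhept-2-enal
Conditions: 9 (excess), second-generation Grubbs catalyst RuCl2(=CHPh)(PCy3)(H2IMes) (5 mol %), CH2Cl2, 40 °C
Reagents that add atoms: none
Why: olefin cross metathesis of an unhindered terminal alkene with an electron-poor 1,1-disubstituted partner that does not homodimerise gives the E-trisubstituted enal and brings in C10, C14 and one ring-A carbon.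

Step 6
Reactants: 10 (2E,5R)-5-{[(tert-butyldiphenylsilyl)oxy]methyl}-2,6-dimethylhept-2-enal
Product: 11 (5R)-5-{[(tert-butyldiphenylsilyl)oxy]methyl}-2,6-dimethylheptanal (both C2 epimers)
Conditions: H2 (1 atm), Pd/C, EtOAc, rt
Reagents that add atoms: none
Why: heterogeneous hydrogenation saturates the conjugated C=C before the aldehyde, and the new centre (future C10) forms without control, which does not matter because it loses its chirality in step 8.

Step 7
Reactants: 11 (5R)-5-{[(tert-butyldiphenylsilyl)oxy]methyl}-2,6-dimethylheptanal; 12 methyl vinyl ketone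
Product: 15 4-[(3R)-3-{[(tert-butyldiphenylsilyl)oxy]methyl}-4-methylpentyl]-4-methylcyclohex-2-en-1-one (both C4 epimers), via pyrrolidine enamine 13 (not isolated), via keto aldehyde 14 (not isolated)
Conditions: pyrrolidine, toluene, reflux (Dean–Stark); then 12, 0 °C to rt; then AcOH, NaOAc, H2O, reflux
Reagents that add atoms: none
Why: Stork enamine Michael addition followed by hydrolysis and intramolecular aldol condensation (Robinson-type annulation of an α,α-disubstituted aldehyde) builds ring A and the quaternary C10, whose two epimers converge in step 8.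

Step 8
Reactants: 15 4-[(3R)-3-{[(tert-butyldiphenylsilyl)oxy]methyl}-4-methylpentyl]-4-methylcyclohex-2-en-1-one
Product: 16 4-[(3R)-3-{[(tert-butyldiphenylsilyl)oxy]methyl}-4-methylpentyl]-4-methylcyclohexa-2,5-dien-1-one
Conditions: 2,3-dichloro-5,6-dicyano-1,4-benzoquinone (DDQ), 1,4-dioxane, reflux
Reagents that add atoms: none
Why: quinone dehydrogenation of a 4,4-disubstituted cyclohexenone cannot go on to a phenol, so it stops at the cross-conjugated dienone and makes C10 prochiral.

Step 9
Reactants: 16 4-[(3R)-3-{[(tert-butyldiphenylsilyl)oxy]methyl}-4-methylpentyl]-4-methylcyclohexa-2,5-dien-1-one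
Product: 17 4-[(3R)-3-(hydroxymethyl)-4-methylpentyl]-4-methylcyclohexa-2,5-dien-1-one
Conditions: Bu4NF, AcOH, THF, rt
Reagents that add atoms: none
Why: fluoride desilylation, buffered with acetic acid so that no free alkoxide or basic fluoride attacks the dienone.

Step 10
Reactants: 17 4-[(3R)-3-(hydroxymethyl)-4-methylpentyl]-4-methylcyclohexa-2,5-dien-1-one
Product: 18 (2R)-2-isopropyl-4-(1-methyl-4-oxocyclohexa-2,5-dien-1-yl)butanal
Conditions: Dess–Martin periodinane, CH2Cl2, 0 °C to rt
Reagents that add atoms: none
Why: Dess–Martin oxidation stops at the aldehyde, runs without base so the α-centre C7 is not epimerised, and leaves the dienone untouched.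

Step 11
Reactants: 18 (2R)-2-isopropyl-4-(1-methyl-4-oxocyclohexa-2,5-dien-1-yl)butanal
Product: 20 (5R,7R,10S)-15-noreudesm-1-ene-3,6-dione (cis-fused; 5β-H; 7α-isopropyl; 10β-methyl), via Breslow enaminol 19 (not isolated)
Conditions: cis-2-(pentafluorophenyl)-5a,10b-dihydro-4H,6H-indeno[2,1-b][1,2,4]triazolo[4,3-d][1,4]oxazin-2-ium tetrafluoroborate (20 mol %; the matched enantiomer, which leads to the 10S series), KN(SiMe3)2 (20 mol %), toluene, 23 °C
Reagents that add atoms: none
Why: The carbene freed from the triazolium salt adds to the formyl group and a proton shift gives the Breslow enaminol 19, in which C6 is nucleophilic; C6 adds to C5, the β-carbon of one enone arm, and proton transfer to the resulting C3 enolate followed by expulsion of the carbene leaves the C6 ketone. The closest known reaction type is the enantioselective intramolecular Stetter desymmetrisation of aldehyde-tethered 4,4-disubstituted cyclohexa-2,5-dienones with aminoindanol-derived triazolylidenes, for which closures of five-membered and of all-carbon six-membered rings are known. Ring B closes in the 6-exo-trig mode. C10 becomes stereogenic by the choice of arm, which is governed by the chiral carbene and, in the same sense, by C7: allylic strain in 19 keeps H7 in the enaminol plane and the isopropyl group anti to the forming bond, and the resulting chair, with isopropyl and C14 both equatorial on the nascent ring, exists only for the arm that leads to 10S. C5 is governed by the tether, which can bring C6 only to the dienone face that bears C9, so H5 and C14 end up cis. The step needs conjugate rather than carbonyl addition and an intact C7 centre up to bond formation; the four-atom tether cannot reach the C3 carbonyl, and base is used in no more than the amount of the triazolium salt, so none is left to enolise the aldehyde.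

Step 12
Reactants: 20 (5R,7R,10S)-15-noreudesm-1-ene-3,6-dione
Product: 22 3,3-(ethylenedioxy)-15-noreudesm-1-en-6-one (trans-fused; 5α-H; 7β-isopropyl; 10β-methyl), via cis keto ketal 21 (not isolated)
Conditions: ethane-1,2-diol, p-toluenesulfonic acid monohydrate (cat.), benzene, reflux (Dean–Stark); then NaOMe, MeOH, 60 °C
Reagents that add atoms: ethane-1,2-diol, OCCO
Why: acid-catalysed ketalisation should take the unhindered enone carbonyl (C10 carries no hydrogen, so C1=C2 cannot migrate, and C6 is flanked by two tertiary carbons), and base-mediated enolisation then equilibrates both α-centres of the C6 ketone under thermodynamic control toward the trans-decalone with equatorial isopropyl, because one cis chair form sets C6 syn-axial to the α-oxygen of the ketal and the other makes C4 and C9 axial.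

Step 13
Reactants: 22 3,3-(ethylenedioxy)-15-noreudesm-1-en-6-one
Product: 24 6β-hydroxy-15-noreudesm-1-en-3-one (5α-H; 7β-isopropyl), via hydroxy ketal 23 (not isolated)
Conditions: NaBH4, MeOH, 0 °C to rt; then 1 M HCl, THF, rt
Reagents that add atoms: water, O
Why: borohydride reduction of a hindered cyclohexanone in which the axial β approach is closed by the syn-axial C14, so hydride enters from the α face and gives the axial 6β-alcohol as with 6-oxo-5α-steroids, while the enone stays masked during the reduction and is released by dilute acid.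

Step 14
Reactants: 24 6β-hydroxy-15-noreudesm-1-en-3-one; 25 iodomethane
Product: 27 6β-hydroxyeudesm-1-en-3-one (4α-methyl; 5α-H; 7β-isopropyl), via dilithium dienolate alkoxide 26 (not isolated)
Conditions: LiN(iPr)2 (2.3 equiv), THF, −78 °C; then 25 (1.1 equiv), −78 to −30 °C; H2O quench
Reagents that add atoms: none
Why: kinetic α'-alkylation of a cyclohexenone, in which C4 is the only enolisable position, the hindered lithium alkoxide is not methylated at low temperature, and iodomethane meets the cross-conjugated enolate on the α face away from C14 and O6 to give the equatorial 4α-methyl group (a centre that becomes planar again in step 16).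

Step 15
Reactants: 27 6β-hydroxyeudesm-1-en-3-one; 28 benzoyl chloride
Product: 29 6β-benzoyloxyeudesm-1-en-3-one
Conditions: 28, pyridine, 4-(dimethylamino)pyridine (cat.), 60 °C
Reagents that add atoms: none
Why: nucleophile-catalysed acylation, driven by heat because the alcohol is axial and flanked by the isopropyl group, installs the final ester with retention at C6 before any other hydroxyl is present.

Step 16
Reactants: 29 6β-benzoyloxyeudesm-1-en-3-one
Product: 30 6β-benzoyloxyeudesma-1,3-dien-3-yl trifluoromethanesulfonate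
Conditions: (CF3SO2)2O, 2,6-di-tert-butyl-4-methylpyridine, CH2Cl2, 0 °C to rt
Reagents that add atoms: trifluoromethanesulfonic anhydride, O=S(=O)(OS(=O)(=O)C(F)(F)F)C(F)(F)F
Why: enol triflate formation by O-sulfonylation of the enone and loss of the C4 proton can give only the 1,3-dienyl triflate, since C2 is vinylic and C10 quaternary, and the non-nucleophilic medium spares the benzoate.

Step 17
Reactants: 30 6β-benzoyloxyeudesma-1,3-dien-3-yl trifluoromethanesulfonate
Product: 31 6β-benzoyloxyeudesma-1,3-diene
Conditions: Pd(OAc)2 (5 mol %), PPh3 (10 mol %), HCO2H, Bu3N, DMF, 60 °C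
Reagents that add atoms: none
Why: palladium-catalysed formate reduction of an enol triflate (oxidative addition to zerovalent palladium, formate exchange, decarboxylation, reductive elimination) replaces the triflate by hydrogen without moving either double bond.

Step 18
Reactants: 31 6β-benzoyloxyeudesma-1,3-diene
Product: 32 6β-benzoyloxyeudesm-3-ene
Conditions: 2-nitrobenzenesulfonohydrazide, Et3N, CH2Cl2, rt
Reagents that add atoms: none
Why: diimide reduction transfers two hydrogens in a concerted syn 1,2-fashion much faster to the disubstituted C1=C2 than to the trisubstituted C3=C4, and it attacks neither the ester nor the remaining olefin.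

Step 19
Reactants: 32 6β-benzoyloxyeudesm-3-ene
Product: 33 6β-benzoyloxy-3α,4α-epoxyeudesmane
Conditions: dimethyldioxirane, acetone, 0 °C
Reagents that add atoms: dimethyldioxirane, CC1(C)OO1
Why: dioxirane epoxidation under neutral conditions, with the β face closed by the axial C14 and the axial 6β-benzoate, delivers oxygen to the α face and sets the C3–O bond of the target.

Step 20
Reactants: 33 6β-benzoyloxy-3α,4α-epoxyeudesmane
Product: 34 6β-benzoyloxyeudesmane-3α,4β-diol, (1R,2S,4aS,7R,8R,8aS)-7,8-dihydroxy-4a,8-dimethyl-2-(propan-2-yl)decahydronaphthalen-1-yl benzoate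
Conditions: HClO4 (cat.), THF–H2O, 0 °C to rt
Reagents that add atoms: water, O
Why: acid-catalysed epoxide hydrolysis in which the Fürst–Plattner (trans-diaxial) rule and the preference for the tertiary carbon coincide, so water attacks C4 from the β face with inversion while the 3α C–O bond is kept, giving the 3α,4β-diaxial diol with the 4α-methyl group.

**Compound list**
1 | (R)-4-benzyl-1,3-oxazolidin-2-one | O=C1N[C@H](Cc2ccccc2)CO1 | starting material
2 | 3-methylbutanoyl chloride | CC(C)CC(=O)Cl | starting material
3 | (R)-4-benzyl-3-(3-methylbutanoyl)-1,3-oxazolidin-2-one | CC(C)CC(=O)N1[C@H](Cc2ccccc2)COC1=O | intermediate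
4 | allyl bromide | C=CCBr | starting material
5 | sodium Z-enolate of 3 | [Na+].CC(C)/C=C(\[O-])N1[C@H](Cc2ccccc2)COC1=O | intermediate
6 | (R)-4-benzyl-3-[(2R)-2-isopropylpent-4-enoyl]-1,3-oxazolidin-2-one | C=CC[C@H](C(C)C)C(=O)N1[C@H](Cc2ccccc2)COC1=O | intermediate
7 | (2R)-2-isopropylpent-4-en-1-ol | C=CC[C@H](C(C)C)CO | intermediate
8 | tert-butyl{[(2R)-2-isopropylpent-4-en-1-yl]oxy}diphenylsilane | C=CC[C@H](C(C)C)CO[Si](c1ccccc1)(c1ccccc1)C(C)(C)C | intermediate
9 | methacrolein | CC(=C)C=O | starting material
10 | (2E,5R)-5-{[(tert-butyldiphenylsilyl)oxy]methyl}-2,6-dimethylhept-2-enal | O=C/C(C)=C/C[C@H](C(C)C)CO[Si](c1ccccc1)(c1ccccc1)C(C)(C)C | intermediate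
11 | (5R)-5-{[(tert-butyldiphenylsilyl)oxy]methyl}-2,6-dimethylheptanal, both C2 epimers | O=CC(C)CC[C@H](C(C)C)CO[Si](c1ccccc1)(c1ccccc1)C(C)(C)C | intermediate
12 | methyl vinyl ketone | C=CC(C)=O | starting material
13 | pyrrolidine enamine of 11 | C(N1CCCC1)=C(C)CC[C@H](C(C)C)CO[Si](c1ccccc1)(c1ccccc1)C(C)(C)C | intermediate
14 | (5R)-5-{[(tert-butyldiphenylsilyl)oxy]methyl}-2,6-dimethyl-2-(3-oxobutyl)heptanal, both C2 epimers | CC(=O)CCC(C)(C=O)CC[C@H](C(C)C)CO[Si](c1ccccc1)(c1ccccc1)C(C)(C)C | intermediate
15 | 4-[(3R)-3-{[(tert-butyldiphenylsilyl)oxy]methyl}-4-methylpentyl]-4-methylcyclohex-2-en-1-one, both C4 epimers | O=C1C=CC(C)(CC[C@H](C(C)C)CO[Si](c2ccccc2)(c2ccccc2)C(C)(C)C)CC1 | intermediate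
16 | 4-[(3R)-3-{[(tert-butyldiphenylsilyl)oxy]methyl}-4-methylpentyl]-4-methylcyclohexa-2,5-dien-1-one | O=C1C=CC(C)(CC[C@H](C(C)C)CO[Si](c2ccccc2)(c2ccccc2)C(C)(C)C)C=C1 | intermediate
17 | 4-[(3R)-3-(hydroxymethyl)-4-methylpentyl]-4-methylcyclohexa-2,5-dien-1-one | O=C1C=CC(C)(CC[C@H](C(C)C)CO)C=C1 | intermediate
18 | (2R)-2-isopropyl-4-(1-methyl-4-oxocyclohexa-2,5-dien-1-yl)butanal | CC(C)[C@@H](CCC1(C)C=CC(=O)C=C1)C=O | intermediate
19 | Breslow enaminol from 18 and the cis-fused triazolylidene (the catalyst part, a single enantiomer, is drawn without stereodescriptors) | CC(C)[C@@H](CCC1(C)C=CC(=O)C=C1)C(O)=C1N(c2c(F)c(F)c(F)c(F)c2F)N=C2COC3Cc4ccccc4C3N12 | intermediate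
20 | (5R,7R,10S)-15-noreudesm-1-ene-3,6-dione, cis-fused (5β-H, 7α-isopropyl, 10β-methyl) | CC(C)[C@H]1CC[C@@]2(C)C=CC(=O)C[C@H]2C1=O | intermediate
21 | 3,3-(ethylenedioxy)-15-noreudesm-1-en-6-one, cis-fused (5β-H, 7α-isopropyl) | CC(C)[C@H]1CC[C@@]2(C)C=CC3(OCCO3)C[C@H]2C1=O | intermediate
22 | 3,3-(ethylenedioxy)-15-noreudesm-1-en-6-one, trans-fused (5α-H, 7β-isopropyl) | CC(C)[C@@H]1CC[C@@]2(C)C=CC3(OCCO3)C[C@@H]2C1=O | intermediate
23 | 3,3-(ethylenedioxy)-15-noreudesm-1-en-6β-ol (5α-H, 7β-isopropyl) | CC(C)[C@@H]1CC[C@@]2(C)C=CC3(OCCO3)C[C@@H]2[C@@H]1O | intermediate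
24 | 6β-hydroxy-15-noreudesm-1-en-3-one (5α-H, 7β-isopropyl) | CC(C)[C@@H]1CC[C@@]2(C)C=CC(=O)C[C@@H]2[C@@H]1O | intermediate
25 | iodomethane | CI | starting material
26 | dilithium C3 dienolate, O6 alkoxide of 24 | [Li+].[Li+].CC(C)[C@@H]1CC[C@@]2(C)C=CC([O-])=C[C@@H]2[C@@H]1[O-] | intermediate
27 | 6β-hydroxyeudesm-1-en-3-one (4α-methyl, 5α-H, 7β-isopropyl) | CC(C)[C@@H]1CC[C@@]2(C)C=CC(=O)[C@@H](C)[C@@H]2[C@@H]1O | intermediate
28 | benzoyl chloride | O=C(Cl)c1ccccc1 | starting material
29 | 6β-benzoyloxyeudesm-1-en-3-one (4α-methyl, 5α-H) | CC(C)[C@@H]1CC[C@@]2(C)C=CC(=O)[C@@H](C)[C@@H]2[C@@H]1OC(=O)c1ccccc1 | intermediate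
30 | 6β-benzoyloxyeudesma-1,3-dien-3-yl trifluoromethanesulfonate | CC(C)[C@@H]1CC[C@@]2(C)C=CC(OS(=O)(=O)C(F)(F)F)=C(C)[C@@H]2[C@@H]1OC(=O)c1ccccc1 | intermediate
31 | 6β-benzoyloxyeudesma-1,3-diene | CC(C)[C@@H]1CC[C@@]2(C)C=CC=C(C)[C@@H]2[C@@H]1OC(=O)c1ccccc1 | intermediate
32 | 6β-benzoyloxyeudesm-3-ene | CC(C)[C@@H]1CC[C@@]2(C)CCC=C(C)[C@@H]2[C@@H]1OC(=O)c1ccccc1 | intermediate
33 | 6β-benzoyloxy-3α,4α-epoxyeudesmane | CC(C)[C@@H]1CC[C@@]2(C)CC[C@H]3O[C@@]3(C)[C@@H]2[C@@H]1OC(=O)c1ccccc1 | intermediate
34 | 6β-benzoyloxyeudesmane-3α,4β-diol, (3R,4R,5S,6R,7S,10S) | CC(C)[C@@H]1CC[C@@]2(C)CC[C@@H](O)[C@](C)(O)[C@@H]2[C@@H]1OC(=O)c1ccccc1 | target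

Total step count: 20. Longest linear sequence: 20 steps (from 1 and 2).

**Steps most likely to fail**

Step 11.
- What may go wrong: the enaminol may form slowly from the α-branched aldehyde. Epimerisation at C7, aldol or benzoin-type self-condensation, and loss of arm selectivity could then overtake ring closure.
- Fallback: the same C5–C6 bond is made by ketyl radical chemistry under substrate control alone.
- Starting from 18, SmI2 with 1,1,1,3,3,3-hexafluoropropan-2-ol in THF at −78 °C is a known ketyl–olefin closure for aldehyde-tethered cyclohexadienones. It should give the cis-fused 6-hydroxy-15-noreudesm-1-en-3-one F1, with the arm chosen by C7 through the same chair with equatorial isopropyl.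
- Dess–Martin oxidation of the carbinol returns to 20.

Step 12.
- What may go wrong: ketalisation may compete at C6 or occur at both carbonyls. The ring-fusion equilibrium may also be incomplete or unfavourable, because the half-chair of the unsaturated ring A puts too little 1,3-diaxial pressure on the cis forms.
- Fallback: ring A is saturated first, which gives a full chair and an ordinary ketone to protect.
- Starting from 20, hydrogenation over Pd/C gives the cis-fused 15-noreudesmane-3,6-dione F2. Ethane-1,2-diol with p-toluenesulfonic acid protects the unhindered C3 ketone, as with 3,6-dioxo steroids, and gives the cis keto ketal F3.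
- NaOMe in methanol equilibrates C5 and C7 to the trans keto ketal F4. NaBH4 then gives the 6β-hydroxy ketal F5, and dilute HCl releases 6β-hydroxy-15-noreudesman-3-one F6.
- DDQ in dioxane dehydrogenates this trans-fused 3-ketone toward C1–C2, as with 5α-3-oxo steroids, and the route is rejoined at 24.

Step 20.
- What may go wrong: the developing tertiary cation may lose a proton from C15 or C5, or undergo a hydride shift from C3, instead of being captured by water on the crowded β face. Benzoyl migration from O6 to O4 through neighbouring-group participation is also possible.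
- Fallback: C4 is built in the opposite order, with oxygen first and methyl last.
- Starting from 33, Al(OiPr)3 in hot toluene isomerises the epoxide to the exocyclic allylic alcohol 6β-benzoyloxyeudesm-4(15)-en-3α-ol F7. Ozonolysis (O3, then Me2S) gives 6β-benzoyloxy-3α-hydroxy-15-noreudesman-4-one F8.
- MeCeCl2 (from MeLi and CeCl3, excess, THF, −78 °C) adds to the C4 ketone faster than to the hindered benzoate. It should attack from the open α face (equatorial attack, the β face being closed by C14 and O6) and give 34 directly.

Further compounds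
F1 | step 11 | cis-fused 6-hydroxy-15-noreudesm-1-en-3-one (5β-H, 7α-isopropyl, both C6 epimers) | CC(C)[C@H]1CC[C@@]2(C)C=CC(=O)C[C@H]2C1O
F2 | step 12 | cis-fused 15-noreudesmane-3,6-dione (5β-H, 7α-isopropyl) | CC(C)[C@H]1CC[C@@]2(C)CCC(=O)C[C@H]2C1=O
F3 | step 12 | 3,3-(ethylenedioxy)-15-noreudesman-6-one, cis-fused (5β-H, 7α-isopropyl) | CC(C)[C@H]1CC[C@@]2(C)CCC3(OCCO3)C[C@H]2C1=O
F4 | step 12 | 3,3-(ethylenedioxy)-15-noreudesman-6-one, trans-fused (5α-H, 7β-isopropyl) | CC(C)[C@@H]1CC[C@@]2(C)CCC3(OCCO3)C[C@@H]2C1=O
F5 | step 12 | 3,3-(ethylenedioxy)-15-noreudesman-6β-ol (5α-H, 7β-isopropyl) | CC(C)[C@@H]1CC[C@@]2(C)CCC3(OCCO3)C[C@@H]2[C@@H]1O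
F6 | step 12 | 6β-hydroxy-15-noreudesman-3-one (5α-H, 7β-isopropyl) | CC(C)[C@@H]1CC[C@@]2(C)CCC(=O)C[C@@H]2[C@@H]1O
F7 | step 20 | 6β-benzoyloxyeudesm-4(15)-en-3α-ol | CC(C)[C@@H]1CC[C@@]2(C)CC[C@@H](O)C(=C)[C@@H]2[C@@H]1OC(=O)c1ccccc1
F8 | step 20 | 6β-benzoyloxy-3α-hydroxy-15-noreudesman-4-one | CC(C)[C@@H]1CC[C@@]2(C)CC[C@@H](O)C(=O)[C@@H]2[C@@H]1OC(=O)c1ccccc1
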